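## Structural features

Dielsianone is a benzil: an ethane-1,2-dione whose two carbonyl carbons carry a 4-methoxyphenyl ring (ring B) and C6 of a 2,2-dimethyl-2H-chromene (ring A fused to the pyran ring C). Ring A is pentasubstituted. Going round it, C4a carries the pyran carbon C4, C5 a free hydroxyl, C6 the diketone, C7 the only hydrogen, C8 a methoxy group and C8a the pyran oxygen O1. There is no stereocentre; the only stereochemical element is the cis C3=C4 alkene held in ring C. The fragile groups are the 1,2-diketone (hydroxide, hydride donors, amines), the styrene-like C3=C4 alkene beside a tertiary allylic aryl ether (strong acid, oxidants) and the C5 hydroxyl, which is chelated to the C6 carbonyl. The real difficulty is regiochemical: C4 must be attached at C4a, the crowded carbon between the C5 and C8a oxygens, and the ring oxygen must be the one on C8a and not the one on C5. The key step uses exactly this arrangement. A formyl group on C4a together with the C8a hydroxyl is a latent heterodiene O=C8a–C4a=C4, and the C3–C2(CH3)2 unit of ring C is isobutene. The C6 acyl group para to C8a makes that heterodiene electron-poor, so it pairs with the electron-rich alkene.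

## Logic of the disconnections

**12 ⇒ 11.** No skeletal bond is cut; the C3=C4 alkene is replaced by a methoxy group on C4 and a hydrogen on C3. C4 then stands at the oxidation level of an aldehyde carbon, so the alkene can be made by elimination and no dehydrogenating oxidant has to meet the electron-rich ring. The price is one stereocentre of no consequence. The forward step must be an acid elimination mild enough for the diketone and for the chromene it creates.

**11 ⇒ 6 + 7 + 8.** Ring C is opened at C4–C3 and at C2–O1. This removes the ring and the stereocentre in one operation and leaves a benzaldehyde (6), a C4 alkene (7) and the source of the C4 methoxy group (8). The cut is made here because C4a lies between two oxygens, so its formyl group and the C8a hydroxyl form a heterodiene, reached through 9 and 10. The forward step must make the C8a oxygen, not the C5 oxygen, the ring oxygen. Both hydroxyls of 6 are nevertheless left free: the C5 hydroxyl is already masked by its hydrogen bond to the C6 carbonyl, and a covalent mask would have to go on the less reactive of two phenols and come off again, at a cost of about four steps.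

**6 ⇒ 4.** The C4a–C4 (aryl–formyl) bond is cut. In 4 the carbon between the two hydroxyls is the only ring position ortho to a phenol, so a phenoxide-directed ortho-formylation has no regiochemical choice; it runs through 5. The gain is a simple trioxygenated benzil. The formylation must tolerate the α-diketone; it is placed after the oxidation because the active methylene of 3 would itself react with a one-carbon electrophile.

**4 ⇒ 3.** One carbonyl of the diketone is taken back to a methylene group, because the resulting aryl benzyl ketone is the direct product of a Friedel–Crafts acylation. The forward step needs an oxidant selective for the doubly activated methylene that leaves the free phenols and the electron-rich ring alone.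

**3 ⇒ 1 + 2.** The C6–C(=O) bond is cut. The ring carbon of 1 that is para to one hydroxyl and ortho to the other is its most nucleophilic position and is exactly where the acyl group belongs. The acyl group then blocks this position and leaves the carbon between the hydroxyls as the only site for the later formylation. Both pieces are commercial. The forward step must give C-acylation at that carbon and not at the crowded one between the hydroxyls.

## Other disconnections considered

**Alternative 1:** The cut removes both aryl–carbonyl bonds of the diketone, C6–C(=O) and C(=O)–C1'. The two carbonyl carbons come from the cyclic oxamide 1,4-dimethylpiperazine-2,3-dione A3.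
- Forward key step: the finished chromene 8-methoxy-5-(methoxymethoxy)-2,2-dimethyl-2H-chromene A2 would be lithiated at C6, next to the methoxymethyl ether, by an alkyllithium base and added to one amide carbonyl of A3. The tetrahedral adduct should hold at low temperature while 4-methoxyphenylmagnesium bromide A4 adds to the second carbonyl. An acid quench would release 1-[8-methoxy-5-(methoxymethoxy)-2,2-dimethyl-2H-chromen-6-yl]-2-(4-methoxyphenyl)ethane-1,2-dione A1, and mild acid would then remove the acetal group to give 12.
- In its favour: the plan is convergent, the fragile diketone appears only at the end and at the right oxidation level, and neither a methylene oxidation nor a formylation of a deactivated ring is needed. On these three points it is the better plan.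
- Against it here: A2 is not a simple compound. From 1, ring C would have to be built on the crowded carbon between the two oxygens while the more nucleophilic position para to a hydroxyl is still open; the chosen plan blocks that position with the acyl group first. The lithiation must also choose C6 over C7, which is ortho to the C8 methoxy group. A protection, a deprotection, cryogenic stoichiometric organometallics and possible double addition of one aryl metal are added.
- Comparison: both plans rest on known reaction types and are equal in that respect. In step count the alternative is at best equal to five steps and more probably two or three longer once a regiocontrolled route to A2 is counted.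

**Alternative 2:** The cut is the C5–C6 bond of ring A, the whole ring being traced to a four-membered ring made from a squaric acid monoester.
- Forward key step: 3-isopropoxy-4-methoxy-4-[(1E,3E)-4-(4-methoxyphenyl)buta-1,3-dienyl]cyclobut-2-en-1-one A6 would be heated. Conrotatory ring opening with the methoxy group turning outwards gives a dienylketene, 6π electrocyclisation forms C5–C6, and tautomerisation gives (E)-5-isopropoxy-4-methoxy-2-(4-methoxystyryl)phenol A5.
- In its favour: every oxygen of ring A is placed by the connectivity of the small ring and not by directing effects, so the substitution pattern is more certain than in the chosen plan, which relies on the innate selectivity of 1 in the acylation. The key step needs no reagent.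
- Against it here: A5 contains neither the diketone nor ring C. The stilbene alkene would have to be oxidised to the diketone in the presence of a 4-methoxyphenol, a hydroquinone monoether prone to quinone formation. The isopropyl ether would have to be cleaved beside two methyl ethers. C4a is still a C–H, so the central regiochemical problem, a pyran on the carbon between two oxygens, is only postponed. A6 itself needs a dienyl-metal addition to the squarate and methylation of a hindered tertiary alkoxide.
- Comparison: the pericyclic cascade is as well founded as the cycloaddition of the chosen plan (equal). In step economy the alternative is clearly worse, roughly twice the five steps.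

**Alternative 3:** The cut is at C8–C7 and C5–C6. Ring A is assembled from the diene 1,4-dimethoxy-2-(3-methylbut-2-enyl)-1,3-bis(trimethylsilyloxy)buta-1,3-diene A8 and the ketal-masked terminal ynone 1,1-dimethoxy-1-(4-methoxyphenyl)but-3-yn-2-one A9.
- Forward key step: the nucleophilic C8 terminus of A8 would add to the unsubstituted alkyne carbon of A9 and C5 to the acyl-bearing carbon, a [4+2] cycloaddition or its stepwise equivalent. 1,4-Loss of methanol aromatises the ring, and acidic work-up removes the silyl groups and the ketal to give 1-[2,4-dihydroxy-5-methoxy-3-(3-methylbut-2-enyl)phenyl]-2-(4-methoxyphenyl)ethane-1,2-dione A7. An oxidative cyclisation of the prenyl group onto the C8a hydroxyl, for example with DDQ, would then give 12.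
- In its favour: the C4a–C4 bond and the complete carbon skeleton exist as soon as ring A exists, the orientation follows from the polarity of the two partners, and neither a formylation nor a methylene oxidation is needed. On these points it is the better plan.
- Against it here: A8 is a tetrasubstituted, moisture-sensitive ketene acetal. Its preparation needs C-prenylation of a 4-methoxyacetoacetate and a double silylation, and its congestion at C4a should slow the cycloaddition. A9 needs its own synthesis. The quinone oxidant must spare an electron-rich trioxygenated ring.
- Comparison: closing ring C from A7 faces the same choice between the C5 and C8a hydroxyls as the chosen key step, so on that selectivity the plans are equal. In step economy the alternative should need about seven to nine steps against five.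

Key step: step 4

Assumption: 11 is formed and used as the racemate (one enantiomer is drawn in its SMILES), which is acceptable because its only stereocentre becomes trigonal in step 5; the exocyclic alkene geometry of the transient 10 is left undefined because both isomers lead to the same product.

## Route

Step 1
Reactants: 1 4-methoxyresorcinol (4-methoxybenzene-1,3-diol); 2 4-methoxyphenylacetic acid
Product: 3 1-(2,4-dihydroxy-5-methoxyphenyl)-2-(4-methoxyphenyl)ethan-1-one
Conditions: BF3·OEt2 (neat), 85 °C; then aq. NaOAc
Reagents that add atoms: none
Why: Friedel–Crafts (Nencki-type) C-acylation, in which BF3 activates the acid and 1 is attacked at the ring carbon para to one hydroxyl and ortho to the other, its most nucleophilic and least crowded site. The product is held as a boron chelate of the ortho-hydroxy ketone, which stops a second acylation and is hydrolysed on work-up.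

Step 2
Reactants: 3 1-(2,4-dihydroxy-5-methoxyphenyl)-2-(4-methoxyphenyl)ethan-1-one
Product: 4 1-(2,4-dihydroxy-5-methoxyphenyl)-2-(4-methoxyphenyl)ethane-1,2-dione
Conditions: SeO2 (1.3 equiv), 1,4-dioxane/H2O, 100 °C
Reagents that add atoms: selenium dioxide, O=[Se]=O
Why: Riley oxidation, in which SeO2 attacks the enol of the methylene flanked by the carbonyl and the anisyl ring and the selenium ester collapses to the 1,2-diketone and elemental selenium. The acyl group tempers the nucleophilicity of the resorcinol ring, so the methylene should react first.

Step 3
Reactants: 4 1-(2,4-dihydroxy-5-methoxyphenyl)-2-(4-methoxyphenyl)ethane-1,2-dione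
Product: 6 2,6-dihydroxy-3-methoxy-5-[2-(4-methoxyphenyl)-2-oxoacetyl]benzaldehyde, via hydroxymethyl intermediate 5 (not isolated)
Conditions: MgCl2 (3 equiv), Et3N (6 equiv), (CH2O)n (8 equiv), MeCN, reflux; then 1 M HCl
Reagents that add atoms: paraformaldehyde (reacts as formaldehyde), C=O
Why: Casnati–Skattebøl ortho-formylation, in which the chloromagnesium phenoxide (ArOMgCl) delivers formaldehyde to the only ring carbon ortho to a phenoxide, the one between the two hydroxyls, giving 5; an Oppenauer-type hydride transfer from its alkoxide to a second formaldehyde then gives the aldehyde. The non-enolisable diketone should be a spectator, because formaldehyde in large excess is the far better hydride acceptor and Et3N does not induce a benzilic rearrangement.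

Step 4
Reactants: 6 2,6-dihydroxy-3-methoxy-5-[2-(4-methoxyphenyl)-2-oxoacetyl]benzaldehyde; 7 isobutene (2-methylprop-1-ene); 8 trimethyl orthoformate
Product: 11 rac-1-(5-hydroxy-4,8-dimethoxy-2,2-dimethyl-3,4-dihydro-2H-chromen-6-yl)-2-(4-methoxyphenyl)ethane-1,2-dione, via dimethyl acetal 9 (not isolated), via methoxy ortho-quinone methide 10 (not isolated)
Conditions: Sc(OTf)3 (10 mol %), 8 (1.5 equiv), 7 (excess, condensed), CH2Cl2, sealed tube, 0 °C to rt; then dilute aq. HCl wash
Reagents that add atoms: none
Why: Sc(OTf)3 catalyses acetal exchange between the aldehyde of 6 and 8 to give 9, and then ionises 9, the C8a hydroxyl pushing out one methoxy group, to give 10, which reacts in its O-protonated (methoxycarbenium) form. The CH2 terminus of 7 bonds to C4 while positive charge builds on the tertiary carbon, and the C8a oxygen then captures that carbon: an asynchronous inverse-electron-demand hetero-[4+2] cycloaddition (Prins-type addition, then oxa-cyclisation) forming C4–C3 and C2–O1. The closest known reaction type is the Lewis acid and orthoformate mediated three-component synthesis of 4-alkoxychromans from salicylaldehydes and alkenes. Ring C is closed in the [4+2] mode, its last bond being attack of the phenolic oxygen on the tertiary cation to complete the six-membered ring. The orientation is fixed by cation stability (tertiary over primary), so the gem-dimethyl carbon ends on oxygen. C4 is the only new stereocentre; nothing controls it, 11 is expected as the racemate, and this is harmless because C4 becomes trigonal in step 5. The selectivity that matters is between the two hydroxyls flanking C4a: the C5 hydroxyl is tied into a resonance-assisted hydrogen bond with the C6 carbonyl and is a poor nucleophile, and because aryl tertiary-alkyl ethers ionise reversibly under the Lewis acid, the closure should also drain towards 11, the isomer that keeps this hydrogen bond. The aldehyde is acetalised far faster than the diaryl diketone, and keeping 8 near 1.5 equivalents plus the acid wash should leave the diketone free.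

Step 5
Reactants: 11 rac-1-(5-hydroxy-4,8-dimethoxy-2,2-dimethyl-3,4-dihydro-2H-chromen-6-yl)-2-(4-methoxyphenyl)ethane-1,2-dione
Product: 12 dielsianone, 1-(5-hydroxy-8-methoxy-2,2-dimethyl-2H-chromen-6-yl)-2-(4-methoxyphenyl)ethane-1,2-dione
Conditions: TsOH·H2O (10 mol %), toluene, 80 °C
Reagents that add atoms: none
Why: Acid-catalysed E1 elimination, in which protonation of the C4 methoxy group gives a benzylic cation stabilised by the ortho oxygens on C5 and C8a, and loss of a C3 proton gives the conjugated chromene, the usual fate of 4-alkoxychromans under TsOH. The C4 stereocentre disappears, and the water of the hydrate returns any ketalised carbonyl to the diketone.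

## Compound list

1 | 4-methoxyresorcinol (4-methoxybenzene-1,3-diol) | COc1ccc(O)cc1O | starting material
2 | 4-methoxyphenylacetic acid | COc1ccc(CC(=O)O)cc1 | starting material
3 | 1-(2,4-dihydroxy-5-methoxyphenyl)-2-(4-methoxyphenyl)ethan-1-one | COc1ccc(CC(=O)c2cc(OC)c(O)cc2O)cc1 | intermediate
4 | 1-(2,4-dihydroxy-5-methoxyphenyl)-2-(4-methoxyphenyl)ethane-1,2-dione | COc1ccc(C(=O)C(=O)c2cc(OC)c(O)cc2O)cc1 | intermediate
5 | 1-[2,4-dihydroxy-3-(hydroxymethyl)-5-methoxyphenyl]-2-(4-methoxyphenyl)ethane-1,2-dione (present as its magnesium salt, not isolated) | COc1ccc(C(=O)C(=O)c2cc(OC)c(O)c(CO)c2O)cc1 | intermediate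
6 | 2,6-dihydroxy-3-methoxy-5-[2-(4-methoxyphenyl)-2-oxoacetyl]benzaldehyde | COc1ccc(C(=O)C(=O)c2cc(OC)c(O)c(C=O)c2O)cc1 | intermediate
7 | isobutene (2-methylprop-1-ene) | C=C(C)C | starting material
8 | trimethyl orthoformate | COC(OC)OC | starting material
9 | 1-[3-(dimethoxymethyl)-2,4-dihydroxy-5-methoxyphenyl]-2-(4-methoxyphenyl)ethane-1,2-dione (not isolated) | COc1ccc(C(=O)C(=O)c2cc(OC)c(O)c(C(OC)OC)c2O)cc1 | intermediate
10 | 1-[2-hydroxy-5-methoxy-3-(methoxymethylidene)-4-oxocyclohexa-1,5-dien-1-yl]-2-(4-methoxyphenyl)ethane-1,2-dione (not isolated; exocyclic alkene geometry not defined; reacts as its O-protonated form) | COC=C1C(O)=C(C(=O)C(=O)c2ccc(OC)cc2)C=C(OC)C1=O | intermediate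
11 | rac-1-(5-hydroxy-4,8-dimethoxy-2,2-dimethyl-3,4-dihydro-2H-chromen-6-yl)-2-(4-methoxyphenyl)ethane-1,2-dione (racemate; the 4S enantiomer is drawn) | COc1ccc(C(=O)C(=O)c2cc(OC)c3c(c2O)[C@@H](OC)CC(C)(C)O3)cc1 | intermediate
12 | dielsianone, 1-(5-hydroxy-8-methoxy-2,2-dimethyl-2H-chromen-6-yl)-2-(4-methoxyphenyl)ethane-1,2-dione | COc1ccc(C(=O)C(=O)c2cc(OC)c3c(c2O)C=CC(C)(C)O3)cc1 | target

## Step count and risk

Total step count: 5. Longest linear sequence: 5 steps (1 or 2 → 3 → 4 → 6 → 11 → 12).

**Step 4 (key step).**
- What may go wrong: ring closure through the C5 oxygen instead of the C8a oxygen; cationic oligomerisation of 7 outrunning its capture by the heterodiene; slow acetalisation of an aldehyde that is hydrogen-bonded on both sides and conjugated to two phenolic donors; ketalisation of the diketone.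
- Fallback: it sets out from 4 and comes back to the route at 12, bypassing steps 3 to 5. Compound 4 would be heated with 3-methylbut-2-enal in pyridine at 120 °C in a sealed vessel, the classical chromenylation of acylresorcinols. Condensation at the carbon between the hydroxyls and loss of water would give the dienone 1-[2-hydroxy-5-methoxy-3-(3-methylbut-2-en-1-ylidene)-4-oxocyclohexa-1,5-dien-1-yl]-2-(4-methoxyphenyl)ethane-1,2-dione F1 (not isolated). Its oxa-6π electrocyclisation closes ring C and gives 12 directly. The ring is built by C–C bond formation to an aldehyde carbon and a pericyclic O–C closure, not by a cationic cycloaddition, and the same chelation of the C5 hydroxyl directs the closure to the C8a oxygen.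

**Step 3.**
- What may go wrong: sluggish substitution on a ring deactivated by the acyl group; hydride transfer from the alkoxide of 5 to the diketone instead of to formaldehyde (a Meerwein–Ponndorf–Verley-type reduction); slow base-induced degradation of the diketone at reflux.
- Fallback: it sets out from 4 and comes back at 6, using a Rieche formylation (Cl2CHOMe, TiCl4, CH2Cl2, 0 °C; then aq. HCl). This delivers the formyl carbon already at the aldehyde oxidation level, under Lewis-acidic and non-basic conditions, with no hydride-transfer stage. Coordination of the phenols to titanium directs the electrophile to the same carbon between the hydroxyls. No new compound is isolated on this way (F0).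

**Step 2.**
- What may go wrong: attack of the oxidant on the free, electron-rich resorcinol ring (ring selenation or oxidative degradation) competing with selenation of the enol; retention of colloidal selenium by the chelating product.
- Fallback: it sets out from 3 and comes back at 4, as a protect–oxidise–release sequence that takes the phenols out of play. Acetylation (Ac2O, pyridine, rt) would give 4-methoxy-6-[2-(4-methoxyphenyl)acetyl]-1,3-phenylene diacetate F2. The same Riley oxidation (SeO2, 1,4-dioxane, 100 °C) on the deactivated ring would give 4-methoxy-6-[2-(4-methoxyphenyl)-2-oxoacetyl]-1,3-phenylene diacetate F3. Brief methanolysis (K2CO3, MeOH, 0 °C), too mild for a benzilic ester rearrangement, would return 4.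

**Step 5.**
- What may go wrong: acid-induced dimerisation or oligomerisation of the electron-rich chromene through the same C4 cation; incomplete conversion because the liberated alcohol re-adds.
- Fallback: it sets out from 11 and comes back at 12, so that the chromene never meets acid. Ionic reduction (Et3SiH 1.2 equiv, CF3CO2H, CH2Cl2, 0 °C) would trap the C4 cation with hydride and give 1-(5-hydroxy-8-methoxy-2,2-dimethyl-3,4-dihydro-2H-chromen-6-yl)-2-(4-methoxyphenyl)ethane-1,2-dione F4. The diketone, whose carbocation would be destabilised by the neighbouring carbonyl, should be spared. Dehydrogenation with DDQ (1,4-dioxane, reflux), a known conversion of 2,2-dimethylchromans into chromenes, would then give 12 under neutral conditions.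

## Further compounds

F1 | step 4 | 1-[2-hydroxy-5-methoxy-3-(3-methylbut-2-en-1-ylidene)-4-oxocyclohexa-1,5-dien-1-yl]-2-(4-methoxyphenyl)ethane-1,2-dione (not isolated; exocyclic alkene drawn cis to the ring carbonyl) | CC(C)=C/C=C1\C(=O)C(OC)=CC(C(=O)C(=O)c2ccc(OC)cc2)=C1O
F0 | step 3 | none | none
F2 | step 2 | 4-methoxy-6-[2-(4-methoxyphenyl)acetyl]-1,3-phenylene diacetate | COc1ccc(CC(=O)c2cc(OC)c(OC(C)=O)cc2OC(C)=O)cc1
F3 | step 2 | 4-methoxy-6-[2-(4-methoxyphenyl)-2-oxoacetyl]-1,3-phenylene diacetate | COc1ccc(C(=O)C(=O)c2cc(OC)c(OC(C)=O)cc2OC(C)=O)cc1
F4 | step 5 | 1-(5-hydroxy-8-methoxy-2,2-dimethyl-3,4-dihydro-2H-chromen-6-yl)-2-(4-methoxyphenyl)ethane-1,2-dione | COc1ccc(C(=O)C(=O)c2cc(OC)c3c(c2O)CCC(C)(C)O3)cc1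
A1 | alternative 1 | 1-[8-methoxy-5-(methoxymethoxy)-2,2-dimethyl-2H-chromen-6-yl]-2-(4-methoxyphenyl)ethane-1,2-dione | COCOc1c(C(=O)C(=O)c2ccc(OC)cc2)cc(OC)c2c1C=CC(C)(C)O2
A2 | alternative 1 | 8-methoxy-5-(methoxymethoxy)-2,2-dimethyl-2H-chromene | COCOc1ccc(OC)c2c1C=CC(C)(C)O2
A3 | alternative 1 | 1,4-dimethylpiperazine-2,3-dione | CN1CCN(C)C(=O)C1=O
A4 | alternative 1 | 4-methoxyphenylmagnesium bromide | COc1ccc([Mg]Br)cc1
A5 | alternative 2 | (E)-5-isopropoxy-4-methoxy-2-(4-methoxystyryl)phenol | COc1ccc(/C=C/c2cc(OC)c(OC(C)C)cc2O)cc1
A6 | alternative 2 | 3-isopropoxy-4-methoxy-4-[(1E,3E)-4-(4-methoxyphenyl)buta-1,3-dienyl]cyclobut-2-en-1-one (racemic) | COc1ccc(/C=C/C=C/C2(OC)C(OC(C)C)=CC2=O)cc1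
A7 | alternative 3 | 1-[2,4-dihydroxy-5-methoxy-3-(3-methylbut-2-enyl)phenyl]-2-(4-methoxyphenyl)ethane-1,2-dione | COc1ccc(C(=O)C(=O)c2cc(OC)c(O)c(CC=C(C)C)c2O)cc1
A8 | alternative 3 | 1,4-dimethoxy-2-(3-methylbut-2-enyl)-1,3-bis(trimethylsilyloxy)buta-1,3-diene (alkene geometry not defined) | COC=C(O[Si](C)(C)C)C(CC=C(C)C)=C(OC)O[Si](C)(C)C
A9 | alternative 3 | 1,1-dimethoxy-1-(4-methoxyphenyl)but-3-yn-2-one | C#CC(=O)C(OC)(OC)c1ccc(OC)cc1
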